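**Retrosynthetic overview**
- Target 13 ⇐ 4,5-epoxy acid 12. The γ-lactone closes last, by 5-exo attack of the carboxyl group on the trisubstituted epoxide with inversion at the quaternary carbon, as in the presumed biosynthesis. 12 is released in the flask from the rigid (E)-epoxy-enoate 10 by saponification and diimide reduction.
- 10 ⇐ epoxy alcohol 8 (oxidation/Wittig, +2 C) ⇐ Sharpless epoxidation of 7, the only allylic alcohol in the triene. This one step fixes site, face and both stereocentres.
- 7 ⇐ ambliofuran 6 (SeO2 oxidation of the terminal E-methyl) ⇐ farnesyl bromide 4 + furan-3-ylmethyl Grignard 5.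
- Rings: the furan is bought (furan-3-ylmethanol); the lactone is the only ring built and is formed in the final step.

Assumption: single-isomer (2E,6E)-farnesol is the commercial terpene feedstock, and the ee of the Sharpless step (typically ≥90%) carries through to the product.

**Step 1**
Reactants: 1 furan-3-ylmethanol
Product: 2 3-(chloromethyl)furan
Conditions: PPh3, NCS, THF, 0 °C → rt; distil
Reagents that add atoms: N-chlorosuccinimide ClN1C(=O)CCC1=O
Why: Appel-type chlorination of a primary alcohol under neutral conditions that the acid-sensitive furan tolerates; no stereocentre.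

**Step 2**
Reactants: 3 (2E,6E)-farnesol
Product: 4 (2E,6E)-farnesyl bromide
Conditions: PBr3 (0.4 equiv), Et2O, −10 → 0 °C; crude used at once
Reagents that add atoms: phosphorus tribromide BrP(Br)Br
Why: PBr3 bromination of a primary allylic alcohol (SN2 on the bromophosphite) at low temperature goes without allylic transposition, so both E olefins are kept.

**Step 3**
Reactants: 2 3-(chloromethyl)furan; 4 (2E,6E)-farnesyl bromide
Product: 6 ambliofuran [3-((3E,7E)-4,8,12-trimethyltrideca-3,7,11-trien-1-yl)furan], via furan-3-ylmethylmagnesium chloride 5 (not isolated)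
Conditions: Mg, THF, 0 °C → rt; then 4, Li2CuCl4 (5 mol%), THF, 0 °C
Reagents that add atoms: none
Why: Kochi/Fouquet–Schlosser copper-catalysed sp3–sp3 Grignard coupling attacks the primary allylic carbon (SN2) with retention of the E olefin and without attack through the furan ring carbon (the known dendrolasin-type coupling); no stereocentre.

**Step 4**
Reactants: 6 ambliofuran
Product: 7 (2E,6E,10E)-13-(furan-3-yl)-2,6,10-trimethyltrideca-2,6,10-trien-1-ol
Conditions: SeO2 (0.3 equiv), t-BuOOH (2 equiv), salicylic acid (0.1 equiv), CH2Cl2, 0 °C → rt; stop near 60% conversion, recycle 6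
Reagents that add atoms: tert-butyl hydroperoxide CC(C)(C)OO (terminal oxidant; the oxygen is passed on through catalytic selenium dioxide O=[Se]=O)
Why: Sharpless–Umbreit catalytic SeO2 allylic oxidation (ene reaction, then [2,3]-shift) selects the E-methyl of the terminal gem-dimethyl olefin and gives the E-allylic alcohol, the only allylic alcohol in the molecule.

**Step 5**
Reactants: 7 allylic alcohol
Product: 8 [(2R,3R)-3-((3E,7E)-10-(furan-3-yl)-3,7-dimethyldeca-3,7-dien-1-yl)-2-methyloxiran-2-yl]methanol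
Conditions: Ti(OiPr)4 (10 mol%), D-(−)-diethyl tartrate (12 mol%), t-BuOOH, 4 Å MS, CH2Cl2, −20 °C
Reagents that add atoms: tert-butyl hydroperoxide CC(C)(C)OO
Why: Katsuki–Sharpless asymmetric epoxidation touches only the olefin bearing the allylic hydroxyl, and D-(−)-tartrate delivers oxygen to the face giving the (2R,3R)-epoxide (L-(+)-tartrate gives 2S,3S with E-allylic alcohols), so both stereocentres of the target are set here by reagent control.

**Step 6**
Reactants: 8 epoxy alcohol
Product: 10 methyl (2E)-3-[(2R,3R)-3-((3E,7E)-10-(furan-3-yl)-3,7-dimethyldeca-3,7-dien-1-yl)-2-methyloxiran-2-yl]prop-2-enoate, via epoxy aldehyde 9 (not isolated)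
Conditions: DMP, pyridine, CH2Cl2, 0 °C → rt; then Ph3P=CHCO2Me, rt
Reagents that add atoms: methyl (triphenylphosphoranylidene)acetate COC(=O)C=P(c1ccccc1)(c1ccccc1)c1ccccc1
Why: Dess–Martin oxidation gives a non-enolisable α-quaternary epoxy aldehyde that is trapped in the same flask by the stabilised ylide (E-selective Wittig olefination); the epoxide stereocentres are not touched.

**Step 7**
Reactants: 10 (E)-epoxy-enoate
Product: 13 (5S)-5-[(1R,4E,8E)-11-(furan-3-yl)-1-hydroxy-4,8-dimethylundeca-4,8-dien-1-yl]-5-methyloxolan-2-one (target), via lithium epoxy-enoate 11 (not isolated), via epoxy acid 12 (not isolated)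
Conditions: LiOH, THF/MeOH/H2O, 0 °C → rt; then KO2CN=NCO2K, AcOH (slow addition, pH 4–5), 0 °C → rt, 12 h
Reagents that add atoms: lithium hydroxide [Li+].[OH-]
Why: Ester hydrolysis followed by diimide reduction (concerted syn H2 transfer, faster at the disubstituted carboxyl-conjugated C=C than at the two trisubstituted olefins, inert to epoxide and furan) converts the rigid E-enoate, whose carboxyl cannot reach the epoxide, into the flexible 4,5-epoxy acid 12, which lactonises in the acetic acid buffer by 5-exo epoxide opening at the tertiary carbon (biomimetic epoxy-acid lactonisation) with inversion there, giving the (5S) quaternary centre, while the carbinol carbon keeps its C–O bond and is (1R).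

**Compound list**
1 | furan-3-ylmethanol | OCc1ccoc1 | starting material
2 | 3-(chloromethyl)furan | ClCc1ccoc1 | intermediate
3 | (2E,6E)-farnesol | CC(C)=CCC/C(C)=C/CC/C(C)=C/CO | starting material
4 | (2E,6E)-farnesyl bromide | CC(C)=CCC/C(C)=C/CC/C(C)=C/CBr | intermediate
5 | furan-3-ylmethylmagnesium chloride | Cl[Mg]Cc1ccoc1 | intermediate
6 | ambliofuran, 3-((3E,7E)-4,8,12-trimethyltrideca-3,7,11-trien-1-yl)furan | C/C(=C\CCc1ccoc1)CC/C=C(\C)CCC=C(C)C | intermediate
7 | (2E,6E,10E)-13-(furan-3-yl)-2,6,10-trimethyltrideca-2,6,10-trien-1-ol | C/C(=C\CCc1ccoc1)CC/C=C(\C)CC/C=C(\C)CO | intermediate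
8 | [(2R,3R)-3-((3E,7E)-10-(furan-3-yl)-3,7-dimethyldeca-3,7-dien-1-yl)-2-methyloxiran-2-yl]methanol | C/C(=C\CCc1ccoc1)CC/C=C(\C)CC[C@H]1O[C@]1(C)CO | intermediate
9 | (2S,3R)-3-((3E,7E)-10-(furan-3-yl)-3,7-dimethyldeca-3,7-dien-1-yl)-2-methyloxirane-2-carbaldehyde | C/C(=C\CCc1ccoc1)CC/C=C(\C)CC[C@H]1O[C@]1(C)C=O | intermediate
10 | methyl (2E)-3-[(2R,3R)-3-((3E,7E)-10-(furan-3-yl)-3,7-dimethyldeca-3,7-dien-1-yl)-2-methyloxiran-2-yl]prop-2-enoate | C/C(=C\CCc1ccoc1)CC/C=C(\C)CC[C@H]1O[C@]1(C)/C=C/C(=O)OC | intermediate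
11 | lithium (2E)-3-[(2R,3R)-3-((3E,7E)-10-(furan-3-yl)-3,7-dimethyldeca-3,7-dien-1-yl)-2-methyloxiran-2-yl]prop-2-enoate | C/C(=C\CCc1ccoc1)CC/C=C(\C)CC[C@H]1O[C@]1(C)/C=C/C(=O)[O-].[Li+] | intermediate
12 | 3-[(2R,3R)-3-((3E,7E)-10-(furan-3-yl)-3,7-dimethyldeca-3,7-dien-1-yl)-2-methyloxiran-2-yl]propanoic acid | C/C(=C\CCc1ccoc1)CC/C=C(\C)CC[C@H]1O[C@]1(C)CCC(=O)O | intermediate
13 | (5S)-5-[(1R,4E,8E)-11-(furan-3-yl)-1-hydroxy-4,8-dimethylundeca-4,8-dien-1-yl]-5-methyloxolan-2-one | C/C(=C\CCc1ccoc1)CC/C=C(\C)CC[C@@H](O)[C@]1(C)CCC(=O)O1 | target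

**Step count**
Total steps: 7. Longest linear sequence: 6 (3 → 4 → 6 → 7 → 8 → 10 → 13; the branch from 1 is equally long).

**Three steps most likely to fail**

Step 7. The telescoped saponification / diimide reduction / lactonisation may over-reduce a trisubstituted olefin. Diimide prefers the disubstituted enoate only by roughly an order of magnitude, and the three stages run without purification. The fallback abandons the reduction of an epoxy-enoate. It sets out from aldehyde 9, isolated after the Dess–Martin oxidation of 8. Still–Gennari olefination (methyl bis(2,2,2-trifluoroethyl)phosphonoacetate, KHMDS, 18-crown-6, THF, −78 °C) gives methyl (2Z)-3-[(2R,3R)-3-((3E,7E)-10-(furan-3-yl)-3,7-dimethyldeca-3,7-dien-1-yl)-2-methyloxiran-2-yl]prop-2-enoate F1. Its cis-placed ester carbonyl opens the epoxide under catalytic CSA in wet CH2Cl2 (same 5-exo mode, inversion at the quaternary carbon, loss of methanol) to give (5S)-5-[(1R,4E,8E)-11-(furan-3-yl)-1-hydroxy-4,8-dimethylundeca-4,8-dien-1-yl]-5-methylfuran-2(5H)-one F2. Conjugate reduction of this butenolide with NiCl2·6H2O/NaBH4 (MeOH, 0 °C) or Stryker's reagent leaves the isolated olefins and the furan alone, and the route comes back at 13.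

Step 4. SeO2/t-BuOOH has to oxidise one of three trisubstituted olefins in the presence of an electron-rich furan; low conversion, enal formation or furan damage are possible. The fallback oxidises before the furan is attached. It sets out from 3, which is acetylated (Ac2O, pyridine) to (2E,6E)-farnesyl acetate F3. SeO2/t-BuOOH then gives (2E,6E,10E)-12-hydroxy-3,7,11-trimethyldodeca-2,6,10-trien-1-yl acetate F4. Treating F4 with three equivalents of Grignard 5 and Li2CuCl4 (THF, −20 → 0 °C) deprotonates the hydroxyl and displaces the allylic acetate, and the route comes back at 7.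

Step 3. The furylmethyl Grignard is prone to Wurtz coupling and the allylic bromide to SN2′ attack. The fallback replaces the Grignard by a sulfone-stabilised carbanion. It sets out from 2 (and uses 4). Sodium benzenesulfinate in DMF gives 3-[(phenylsulfonyl)methyl]furan F5. Deprotonation (n-BuLi, THF, −78 °C) and alkylation with 4 give 3-[(3E,7E)-4,8,12-trimethyl-1-(phenylsulfonyl)trideca-3,7,11-trien-1-yl]furan F6. Reductive desulfonylation (Na/Hg, Na2HPO4, MeOH, −20 °C) brings the route back at 6.

**Further compounds**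
F1 | step 7 | methyl (2Z)-3-[(2R,3R)-3-((3E,7E)-10-(furan-3-yl)-3,7-dimethyldeca-3,7-dien-1-yl)-2-methyloxiran-2-yl]prop-2-enoate | C/C(=C\CCc1ccoc1)CC/C=C(\C)CC[C@H]1O[C@]1(C)/C=C\C(=O)OC
F2 | step 7 | (5S)-5-[(1R,4E,8E)-11-(furan-3-yl)-1-hydroxy-4,8-dimethylundeca-4,8-dien-1-yl]-5-methylfuran-2(5H)-one | C/C(=C\CCc1ccoc1)CC/C=C(\C)CC[C@@H](O)[C@]1(C)C=CC(=O)O1
F3 | step 4 | (2E,6E)-farnesyl acetate | CC(=O)OC/C=C(\C)CC/C=C(\C)CCC=C(C)C
F4 | step 4 | (2E,6E,10E)-12-hydroxy-3,7,11-trimethyldodeca-2,6,10-trien-1-yl acetate | CC(=O)OC/C=C(\C)CC/C=C(\C)CC/C=C(\C)CO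
F5 | step 3 | 3-[(phenylsulfonyl)methyl]furan | O=S(=O)(Cc1ccoc1)c1ccccc1
F6 | step 3 | 3-[(3E,7E)-4,8,12-trimethyl-1-(phenylsulfonyl)trideca-3,7,11-trien-1-yl]furan | CC(C)=CCC/C(C)=C/CC/C(C)=C/CC(c1ccoc1)S(=O)(=O)c1ccccc1
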